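**Plan**

- Retrosynthesis: the C3–OH is traced back to a C3–Si bond (oxidation with retention). The pyran ring is then cut at O1–C2 and C3–C4 into an ortho-quinone methide of ring A and an (E)-β-silylstyrene carrying ring B.
- Enabling feature: ring C holds the four-atom unit O1–C8a=C4a–C4, which is a 1-oxadiene once C8a–O1 is a carbonyl and C4 an exocyclic methylene. The remaining C2–C3 unit carries aryl (C2) and oxygen (C3) trans, which is the image of an E-alkene bearing aryl and a hydroxyl surrogate.
- Further cuts: C4 from ring A (formylation, reduction), the C8–prenyl bond (ortho-lithiation), the vinyl C–Si bond (hydrosilylation) and the alkyne carbon (aldehyde homologation).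
- Forward: the ring-A salicyl alcohol (steps 1–6) and the styrylsilane (steps 7–9) are made separately and joined in step 10, which closes ring C, the only ring formed. Step 11 unmasks the three hydroxyls.
- Stereochemistry: the E-alkene geometry gives 2,3-trans, the chiral phosphoric acid sets the absolute sense (2R,3S), and the C–Si oxidation retains C3.

Key step: step 10

Assumption: the chiral acid is used as the enantiomer that delivers the (2R,3S) adduct. Ring A carries a TIPS ether (more robust through formylation-stage handling and reduction) and ring B a TBS ether.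

**Route**

Step 1
Reactants: 1 5-methoxyresorcinol
Product: 2 1-methoxy-3,5-bis(methoxymethoxy)benzene
Conditions: NaH, MOMCl, DMF, 0 °C → rt
Reagents that add atoms: chloromethyl methyl ether (MOMCl), COCCl
Why: Williamson-type O-alkylation of both phenoxides should cap the hydroxyls as MOM acetals, which later act as ortho-directing groups.

Step 2
Reactants: 2 1-methoxy-3,5-bis(methoxymethoxy)benzene; 3 prenyl bromide
Product: 5 5-methoxy-1,3-bis(methoxymethoxy)-2-(3-methylbut-2-en-1-yl)benzene, via aryllithium 4 (not isolated)
Conditions: n-BuLi, THF, 0 °C → rt; then CuI (10 mol %), 3, −78 °C → rt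
Reagents that add atoms: none
Why: Directed ortho-metalation should take place at the carbon between the two chelating OMOM groups (the positions flanked by OMOM and OMe are less acidified), and copper-catalysed SN2 allylation of the aryllithium by the primary allylic bromide installs the linear prenyl group.

Step 3
Reactants: 5 5-methoxy-1,3-bis(methoxymethoxy)-2-(3-methylbut-2-en-1-yl)benzene
Product: 6 5-methoxy-2-(3-methylbut-2-en-1-yl)benzene-1,3-diol
Conditions: 3 M aq HCl, MeOH, rt → 40 °C
Reagents that add atoms: none
Why: Acid-catalysed acetal methanolysis should release both phenols, the mild temperature being chosen so that acetal cleavage outpaces acid-induced cyclisation of the prenyl group.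

Step 4
Reactants: 6 5-methoxy-2-(3-methylbut-2-en-1-yl)benzene-1,3-diol
Product: 8 2,4-dihydroxy-6-methoxy-3-(3-methylbut-2-en-1-yl)benzaldehyde, via aryl iminium chloride 7 (not isolated)
Conditions: POCl3, DMF, MeCN, 0 °C → rt; then H2O (NaOAc-buffered), rt → 40 °C
Reagents that add atoms: N,N-dimethylformamide, CN(C)C=O; water, O
Why: Vilsmeier–Haack formylation should attack one of the two equivalent free ring positions (each ortho to one hydroxyl and para to the other), so only one regioisomer can form, and buffered hydrolysis of the iminium salt gives the aldehyde.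

Step 5
Reactants: 8 2,4-dihydroxy-6-methoxy-3-(3-methylbut-2-en-1-yl)benzaldehyde
Product: 9 2-hydroxy-6-methoxy-3-(3-methylbut-2-en-1-yl)-4-(triisopropylsilyloxy)benzaldehyde
Conditions: TIPSCl (1.05 equiv), imidazole, DMF, 0 °C → rt
Reagents that add atoms: chlorotriisopropylsilane (TIPSCl), CC(C)[Si](Cl)(C(C)C)C(C)C
Why: Chemoselective silylation should occur at the hydroxyl para to the formyl group, which is the more acidic one and is not tied up in the intramolecular hydrogen bond that deactivates the ortho hydroxyl.

Step 6
Reactants: 9 2-hydroxy-6-methoxy-3-(3-methylbut-2-en-1-yl)-4-(triisopropylsilyloxy)benzaldehyde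
Product: 10 2-(hydroxymethyl)-3-methoxy-6-(3-methylbut-2-en-1-yl)-5-(triisopropylsilyloxy)phenol
Conditions: NaBH4, THF–EtOH, 0 °C; pH 7 buffer work-up; used without storage
Reagents that add atoms: none
Why: Borohydride reduction of the aldehyde should give the salicyl alcohol under non-acidic conditions, which matters because this electron-rich benzylic alcohol ionises easily.

Step 7
Reactants: 11 4-hydroxybenzaldehyde
Product: 12 4-(tert-butyldimethylsilyloxy)benzaldehyde
Conditions: TBSCl, imidazole, DMF, rt
Reagents that add atoms: tert-butyldimethylsilyl chloride (TBSCl), CC(C)(C)[Si](C)(C)Cl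
Why: Imidazole-promoted silylation of a phenol is a standard protection and should proceed cleanly.

Step 8
Reactants: 12 4-(tert-butyldimethylsilyloxy)benzaldehyde
Product: 13 tert-butyl(4-ethynylphenoxy)dimethylsilane
Conditions: TMSCHN2, n-BuLi, THF, −78 °C → rt
Reagents that add atoms: (trimethylsilyl)diazomethane, C[Si](C)(C)C=[N+]=[N-]
Why: The Colvin rearrangement (Shioiri one-carbon homologation) with lithiated trimethylsilyldiazomethane should convert the aryl aldehyde directly into the terminal alkyne and avoids the basic methanol of other homologations, which would cleave the aryl silyl ether.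

Step 9
Reactants: 13 tert-butyl(4-ethynylphenoxy)dimethylsilane; 14 benzyldimethylsilane
Product: 15 (E)-benzyl{2-[4-(tert-butyldimethylsilyloxy)phenyl]ethenyl}dimethylsilane
Conditions: Pt2(dvds)3 (Karstedt, 0.5 mol %), t-Bu3P (1 mol %), THF, rt
Reagents that add atoms: none
Why: Platinum(0)-catalysed hydrosilylation (Chalk–Harrod syn addition) with a bulky phosphine should place silicon on the terminal carbon and hydrogen cis to it, giving the E-β-vinylsilane.

Step 10
Reactants: 10 2-(hydroxymethyl)-3-methoxy-6-(3-methylbut-2-en-1-yl)-5-(triisopropylsilyloxy)phenol; 15 (E)-benzyl{2-[4-(tert-butyldimethylsilyloxy)phenyl]ethenyl}dimethylsilane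
Product: 17 (2R,3S)-3-(benzyldimethylsilyl)-2-[4-(tert-butyldimethylsilyloxy)phenyl]-5-methoxy-8-(3-methylbut-2-en-1-yl)-7-(triisopropylsilyloxy)chromane, via ortho-quinone methide 16 (not isolated)
Conditions: TRIP (10 mol %, enantiomer chosen for the configuration of 17), 15 (1.5 equiv), 3 Å MS, toluene, −20 °C, slow addition of 10; Et3N quench
Reagents that add atoms: none
Why: Proposed new method: the phosphoric acid should ionise the trioxygenated benzylic alcohol 10 to ortho-quinone methide 16 and stay hydrogen-bonded to its carbonyl oxygen, and the silicon-bearing alkene carbon of 15 then attacks the methide carbon (C3–C4) while positive charge builds on the other alkene carbon, where the p-silyloxyphenyl ring and the β-C–Si bond both stabilise it, before O1 closes onto it (O1–C2) in an asynchronous inverse-demand hetero-[4+2]. The closest known reaction types are thermal or acid-promoted ortho-quinone methide/styrene hetero-Diels–Alder reactions giving flavans and chiral phosphoric acid-catalysed [4+2] cycloadditions of in situ generated ortho-quinone methides with electron-rich alkenes, whereas an enantioselective version with a β-silylstyrene lacking a hydrogen-bond donor has not been described. Ring C (the dihydropyran) is closed by intermolecular [4+2] cycloaddition of the O1=C8a–C4a=C4 heterodiene across the C2=C3 alkene. The 2,3-trans relation follows from suprafacial addition to the E-alkene, which keeps aryl and silicon on opposite faces whichever endo or exo approach is taken, and the absolute configuration (2R,3S) is set by the alkene face that the catalyst pocket presents to the bound methide. The step needs regioselectivity, secured by the matched aryl and β-silicon stabilisation at C2, and suppression of methide self-condensation and of desilylative allylation, addressed by slow addition of 10 to excess 15 at low temperature and an amine quench before work-up.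

Step 11
Reactants: 17 (2R,3S)-3-(benzyldimethylsilyl)-2-[4-(tert-butyldimethylsilyloxy)phenyl]-5-methoxy-8-(3-methylbut-2-en-1-yl)-7-(triisopropylsilyloxy)chromane
Product: 19 8-prenylafzelechin 5-methyl ether [(2R,3S)-2-(4-hydroxyphenyl)-5-methoxy-8-(3-methylbut-2-en-1-yl)chromane-3,7-diol], via silanol 18 (not isolated)
Conditions: TBAF (5 equiv), THF, 0 °C → rt; then KHCO3, 30 % aq H2O2, MeOH, rt → 40 °C; aq NH4Cl work-up
Reagents that add atoms: hydrogen peroxide, OO
Why: In this Tamao–Fleming oxidation fluoride should cleave the benzyl–silicon bond and both aryl silyl ethers, and hydroperoxide then induces 1,2-migration of C3 from silicon to oxygen with retention, so the 2,3-trans (2R,3S) arrangement is carried into the target.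

**Compound list**

1 | 5-methoxyresorcinol | COc1cc(O)cc(O)c1 | starting material
2 | 1-methoxy-3,5-bis(methoxymethoxy)benzene | COCOc1cc(OC)cc(OCOC)c1 | intermediate
3 | prenyl bromide (1-bromo-3-methylbut-2-ene) | CC(C)=CCBr | starting material
4 | 2-lithio-5-methoxy-1,3-bis(methoxymethoxy)benzene (aryllithium; not isolated) | [Li]c1c(OCOC)cc(OC)cc1OCOC | intermediate
5 | 5-methoxy-1,3-bis(methoxymethoxy)-2-(3-methylbut-2-en-1-yl)benzene | COCOc1cc(OC)cc(OCOC)c1CC=C(C)C | intermediate
6 | 5-methoxy-2-(3-methylbut-2-en-1-yl)benzene-1,3-diol | COc1cc(O)c(CC=C(C)C)c(O)c1 | intermediate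
7 | N-[2,4-dihydroxy-6-methoxy-3-(3-methylbut-2-en-1-yl)benzylidene]-N-methylmethanaminium chloride (aryl iminium chloride; not isolated) | COc1cc(O)c(CC=C(C)C)c(O)c1C=[N+](C)C.[Cl-] | intermediate
8 | 2,4-dihydroxy-6-methoxy-3-(3-methylbut-2-en-1-yl)benzaldehyde | COc1cc(O)c(CC=C(C)C)c(O)c1C=O | intermediate
9 | 2-hydroxy-6-methoxy-3-(3-methylbut-2-en-1-yl)-4-(triisopropylsilyloxy)benzaldehyde | COc1cc(O[Si](C(C)C)(C(C)C)C(C)C)c(CC=C(C)C)c(O)c1C=O | intermediate
10 | 2-(hydroxymethyl)-3-methoxy-6-(3-methylbut-2-en-1-yl)-5-(triisopropylsilyloxy)phenol | COc1cc(O[Si](C(C)C)(C(C)C)C(C)C)c(CC=C(C)C)c(O)c1CO | intermediate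
11 | 4-hydroxybenzaldehyde | O=Cc1ccc(O)cc1 | starting material
12 | 4-(tert-butyldimethylsilyloxy)benzaldehyde | CC(C)(C)[Si](C)(C)Oc1ccc(C=O)cc1 | intermediate
13 | tert-butyl(4-ethynylphenoxy)dimethylsilane | C#Cc1ccc(O[Si](C)(C)C(C)(C)C)cc1 | intermediate
14 | benzyldimethylsilane | C[SiH](C)Cc1ccccc1 | starting material
15 | (E)-benzyl{2-[4-(tert-butyldimethylsilyloxy)phenyl]ethenyl}dimethylsilane | CC(C)(C)[Si](C)(C)Oc1ccc(/C=C/[Si](C)(C)Cc2ccccc2)cc1 | intermediate
16 | 3-methoxy-6-methylidene-2-(3-methylbut-2-en-1-yl)... ortho-quinone methide: 5-methoxy-6-methylidene-2-(3-methylbut-2-en-1-yl)-3-(triisopropylsilyloxy)cyclohexa-2,4-dien-1-one (not isolated) | C=C1C(=O)C(CC=C(C)C)=C(O[Si](C(C)C)(C(C)C)C(C)C)C=C1OC | intermediate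
17 | (2R,3S)-3-(benzyldimethylsilyl)-2-[4-(tert-butyldimethylsilyloxy)phenyl]-5-methoxy-8-(3-methylbut-2-en-1-yl)-7-(triisopropylsilyloxy)chromane | COc1cc(O[Si](C(C)C)(C(C)C)C(C)C)c(CC=C(C)C)c2c1C[C@H]([Si](C)(C)Cc1ccccc1)[C@@H](c1ccc(O[Si](C)(C)C(C)(C)C)cc1)O2 | intermediate
18 | (2R,3S)-3-(hydroxydimethylsilyl)-2-(4-hydroxyphenyl)-5-methoxy-8-(3-methylbut-2-en-1-yl)chroman-7-ol (silanol; not isolated) | COc1cc(O)c(CC=C(C)C)c2c1C[C@H]([Si](C)(C)O)[C@@H](c1ccc(O)cc1)O2 | intermediate
19 | 8-prenylafzelechin 5-methyl ether, (2R,3S)-2-(4-hydroxyphenyl)-5-methoxy-8-(3-methylbut-2-en-1-yl)chromane-3,7-diol | COc1cc(O)c(CC=C(C)C)c2c1C[C@H](O)[C@@H](c1ccc(O)cc1)O2 | target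

**Count and risks**

Total steps: 11. Longest linear sequence: 8 (steps 1–6, 10, 11).

Steps most likely to fail:

1. Step 10 (proposed new method). The catalyst may discriminate poorly between the two faces of an alkene that offers it no hydrogen-bond handle. The methide may also be consumed by attack of the free ring position of a second molecule. The β-silyl cation may lose silicon instead of closing, or the adduct may reopen at O1–C2 under acid, in both cases giving a ring-opened allylation product. Fallback with known chemistry, setting out from 9 and 13 and returning at 19: alkyne 13 is hydroborated with catecholborane to the (E)-alkenyl catechol boronate F1, which is hydrolysed to (E)-2-[4-(tert-butyldimethylsilyloxy)phenyl]ethenylboronic acid F2. F2 is condensed with salicylaldehyde 9 under secondary-amine promotion (Petasis-type borono-Mannich reaction, then cyclisation with loss of the amine) to the racemic 2-aryl-2H-chromene (flav-3-ene) F3. Copper-catalysed enantioselective protoboration (B2pin2, MeOH, chiral bisphosphine), run as a kinetic resolution, should add boron to C3 anti to the C2 aryl group of the matched enantiomer. It acts only on the styrenic C3=C4 bond and leaves the prenyl group alone, giving the trans-3-boryl flavan F4. Oxidation with NaBO3 proceeds with retention to the flavan-3-ol bis-silyl ether F5, and TBAF alone then gives 19.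

2. Step 11. Fluoride-activated silicon lies antiperiplanar to the O1–C2 bond and may eliminate (Peterson-type opening of the pyran ring) faster than it is oxidised. The liberated electron-rich phenolates may be degraded by basic peroxide, and prolonged base exposure may epimerise C2 through a ring-B quinone methide. Fallback, setting out from 13 and returning at 19: 13 is hydrosilylated (Pt) with 1,1,1,3,5,5,5-heptamethyltrisiloxane to the (E)-alkenyl trisiloxane F6, which is taken through the step-10 cycloaddition with 10 to the 3-trisiloxanyl flavan F7. Its oxygen-substituted silicon should be oxidised by bicarbonate-buffered H2O2 (KHF2 as a mild activator if needed) without TBAF, so the phenols stay protected during the oxidation and no naked fluoride meets the β-aryloxy silane. This gives the flavan-3-ol bis-silyl ether F5, and TBAF in a separate non-oxidative step gives 19.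

3. Step 3. Under the acid needed for acetal cleavage the freed phenol may add across the prenyl double bond (2,2-dimethylchroman formation), or the alkene may take up HCl or methanol. Fallback, setting out from 1 and returning at 6: a fluoride-labile directing acetal replaces MOM. 1 is converted with SEMCl/NaH into 1-methoxy-3,5-bis{[2-(trimethylsilyl)ethoxy]methoxy}benzene F8, lithiated with n-BuLi to the 2-lithio bis-SEM ether F9, and allylated with 3 (CuI cat.) to the 2-prenyl bis-SEM ether F10. TBAF with ethylenediamine as formaldehyde scavenger (DMF, 50 °C) then releases 6 without any acid.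

**Further compounds**

F1 | step 10 | (E)-2-{2-[4-(tert-butyldimethylsilyloxy)phenyl]ethenyl}-1,3,2-benzodioxaborole | CC(C)(C)[Si](C)(C)Oc1ccc(/C=C/B2Oc3ccccc3O2)cc1
F2 | step 10 | (E)-2-[4-(tert-butyldimethylsilyloxy)phenyl]ethenylboronic acid | CC(C)(C)[Si](C)(C)Oc1ccc(/C=C/B(O)O)cc1
F3 | step 10 | racemic 2-[4-(tert-butyldimethylsilyloxy)phenyl]-5-methoxy-8-(3-methylbut-2-en-1-yl)-7-(triisopropylsilyloxy)-2H-chromene | COc1cc(O[Si](C(C)C)(C(C)C)C(C)C)c(CC=C(C)C)c2c1C=CC(c1ccc(O[Si](C)(C)C(C)(C)C)cc1)O2
F4 | step 10 | 2,3-trans-3-(pinacolatoboryl)flavan bis-silyl ether, same spatial arrangement as 19 (CIP 2S,3S because boron ranks below carbon) | COc1cc(O[Si](C(C)C)(C(C)C)C(C)C)c(CC=C(C)C)c2c1C[C@H](B1OC(C)(C)C(C)(C)O1)[C@@H](c1ccc(O[Si](C)(C)C(C)(C)C)cc1)O2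
F5 | step 10 | (2R,3S)-2-[4-(tert-butyldimethylsilyloxy)phenyl]-5-methoxy-8-(3-methylbut-2-en-1-yl)-7-(triisopropylsilyloxy)chroman-3-ol | COc1cc(O[Si](C(C)C)(C(C)C)C(C)C)c(CC=C(C)C)c2c1C[C@H](O)[C@@H](c1ccc(O[Si](C)(C)C(C)(C)C)cc1)O2
F6 | step 11 | (E)-3-{2-[4-(tert-butyldimethylsilyloxy)phenyl]ethenyl}-1,1,1,3,5,5,5-heptamethyltrisiloxane | CC(C)(C)[Si](C)(C)Oc1ccc(/C=C/[Si](C)(O[Si](C)(C)C)O[Si](C)(C)C)cc1
F7 | step 11 | (2R,3S)-2-[4-(tert-butyldimethylsilyloxy)phenyl]-3-(1,1,1,3,5,5,5-heptamethyltrisiloxan-3-yl)-5-methoxy-8-(3-methylbut-2-en-1-yl)-7-(triisopropylsilyloxy)chromane | COc1cc(O[Si](C(C)C)(C(C)C)C(C)C)c(CC=C(C)C)c2c1C[C@H]([Si](C)(O[Si](C)(C)C)O[Si](C)(C)C)[C@@H](c1ccc(O[Si](C)(C)C(C)(C)C)cc1)O2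
F8 | step 3 | 1-methoxy-3,5-bis{[2-(trimethylsilyl)ethoxy]methoxy}benzene | COc1cc(OCOCC[Si](C)(C)C)cc(OCOCC[Si](C)(C)C)c1
F9 | step 3 | 2-lithio-5-methoxy-1,3-bis{[2-(trimethylsilyl)ethoxy]methoxy}benzene (not isolated) | [Li]c1c(OCOCC[Si](C)(C)C)cc(OC)cc1OCOCC[Si](C)(C)C
F10 | step 3 | 5-methoxy-2-(3-methylbut-2-en-1-yl)-1,3-bis{[2-(trimethylsilyl)ethoxy]methoxy}benzene | COc1cc(OCOCC[Si](C)(C)C)c(CC=C(C)C)c(OCOCC[Si](C)(C)C)c1
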